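Labdane numbering is used throughout.

**Plan**

- **Cuts.** The C19 acetate. C9–C10 of ring B, with Me3Si on C17 as electrofuge and O19 tied to C10 as leaving group. C12–C13 by Suzuki–Miyaura coupling to a purchased butenolide. C9–C11 and C8–C17 by alkyne carbometalation, C8≡C9 by homologation, C4–C18 by Birch alkylation, and C6–C7 by benzylic alkylation.
- **Enabling feature.** On ring A the axial C19 oxygen and C10 are 1,3-diaxial. O19 can therefore be bonded to C10 in a temporary five-membered ether ring (C4–C19–O–C10–C5, a 6-oxabicyclo[3.2.1]octane). The C8=C17 methylene next to C9 is the mark of an allylsilane terminator.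
- **Forward order.** Ring A comes from the arene of 1 by Birch reduction, and the butenolide ring is brought in ready-made as 18. The temporary ether ring is set up through a lactone and the C6–C16 chain is grown on it. Ring B is closed last, in the same event that opens the ether.
- **Stereochemistry.** C4 comes from the pyrrolidine auxiliary in the Birch methylation. C5 and the C10–O bond come from anti protolactonisation under control of C4. C10 is set by inversion at C10–O, and C9 by the Z-allylsilane (from syn-carbocupration) reacting in a chair transition state.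

Key step: step 12

Assumption: the (R)-auxiliary is taken to direct methylation of enolate 7 to the face that gives (R)-C4; if the sense proves opposite, the equally available (S)-amine is used and nothing else changes.

**Step 1**
Reactants: 1 2,3-dimethylbenzoyl chloride; 2 (R)-2-(methoxymethyl)pyrrolidine
Product: 3 (R)-(2,3-dimethylphenyl)[2-(methoxymethyl)pyrrolidin-1-yl]methanone
Conditions: Et3N, CH2Cl2, 0 °C → rt
Reagents that add atoms: none
Why: Schotten–Baumann-type N-acylation of a secondary amine by an aroyl chloride is fast and leaves the pyrrolidine stereocentre untouched.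

**Step 2**
Reactants: 3 amide; 4 tert-butyl(2-iodoethoxy)dimethylsilane
Product: 6 (R)-{2-[3-(tert-butyldimethylsilyloxy)propyl]-3-methylphenyl}[2-(methoxymethyl)pyrrolidin-1-yl]methanone, via benzylic lithium species 5 (not isolated)
Conditions: LDA (1.1 equiv), THF, −78 °C; then 4, −78 → 0 °C
Reagents that add atoms: none
Why: Lateral lithiation of an ortho-toluamide is directed by the tertiary amide to the 2-methyl group (C6), and SN2 alkylation of the benzylic anion by the primary iodide adds C7 and C8.

**Step 3**
Reactants: 6 chain-extended benzamide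
Product: 8 {(1R)-2-[3-(tert-butyldimethylsilyloxy)propyl]-1,3-dimethylcyclohexa-2,5-dien-1-yl}[(2R)-2-(methoxymethyl)pyrrolidin-1-yl]methanone, via potassium amide enolate 7 (not isolated)
Conditions: K (2.3 equiv), NH3(l)/THF, t-BuOH (1.0 equiv), −78 °C; piperylene; MeI, −78 °C; NH4Cl
Reagents that add atoms: iodomethane, CI
Why: In this asymmetric Birch reduction–alkylation of a chiral benzamide the arene is reduced at the ipso and para carbons, both alkyl groups stay on the surviving C5=C10 bond, and the chelated enolate is methylated on the face away from the methoxymethyl arm, which sets quaternary C4 as R.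

**Step 4**
Reactants: 8 cyclohexadiene amide
Product: 9 {(1R)-2-[3-(tert-butyldimethylsilyloxy)propyl]-1,3-dimethylcyclohex-2-en-1-yl}[(2R)-2-(methoxymethyl)pyrrolidin-1-yl]methanone
Conditions: H2 (1 atm), Pd/C, EtOAc, rt, stopped after one equivalent of H2
Reagents that add atoms: none
Why: Chemoselective catalytic hydrogenation saturates the cis-disubstituted C2=C3 alkene, while the tetrasubstituted C5=C10 alkene is inert under these conditions.

**Step 5**
Reactants: 9 cyclohexene amide
Product: 10 (1R,5S,8R)-8-(3-hydroxypropyl)-1,5-dimethyl-6-oxabicyclo[3.2.1]octan-7-one (C19(=O)–O–C10 lactone, C6 chain syn to the lactone bridge)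
Conditions: TsOH·H2O (2.5 equiv), toluene, 90 °C; aq. NaHCO3 work-up
Reagents that add atoms: water, O
Why: In this acid-induced lactonisation of a β,γ-unsaturated amide the proton adds to C5 anti to the amide oxygen, which closes on tertiary C10 from the C19 face, so C4 sets C5 (H trans to the bridge, C6 cis to C19) and the C10–O bond, subsequent hydrolysis releases the auxiliary irreversibly, the silyl ether is hydrolysed in the same pot, and any ether formed at C10 by the freed C8 hydroxyl reopens under the same acid.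

**Step 6**
Reactants: 10 lactone alcohol
Product: 11 3-[(1R,5S,8R)-1,5-dimethyl-7-oxo-6-oxabicyclo[3.2.1]octan-8-yl]propanal
Conditions: TEMPO (10 mol %), PhI(OAc)2 (1.1 equiv), CH2Cl2, rt
Reagents that add atoms: none
Why: Oxoammonium (TEMPO) oxidation of a primary alcohol stops at the aldehyde and does not touch the lactone.

**Step 7**
Reactants: 11 lactone aldehyde
Product: 12 (1R,5S,8R)-8-(but-3-yn-1-yl)-1,5-dimethyl-6-oxabicyclo[3.2.1]octan-7-one
Conditions: dimethyl (1-diazo-2-oxopropyl)phosphonate, K2CO3, MeOH, 0 °C → rt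
Reagents that add atoms: dimethyl (1-diazo-2-oxopropyl)phosphonate, COP(=O)(OC)C(=[N+]=[N-])C(C)=O
Why: Ohira–Bestmann (Seyferth–Gilbert) homologation converts the C8 aldehyde into the C8≡C9 terminal alkyne, and the lactone, hindered at both the acyl and the tertiary alkyl side, is not methanolysed.

**Step 8**
Reactants: 12 lactone alkyne
Product: 13 (1S,2R,3R)-2-(but-3-yn-1-yl)-3-(hydroxymethyl)-1,3-dimethylcyclohexan-1-ol
Conditions: LiAlH4, THF, 0 → 50 °C; aq. NaOH work-up
Reagents that add atoms: none
Why: Hydride reduction of the lactone cleaves only the acyl C19–O bond, so C10 keeps its oxygen and configuration, and the terminal alkyne is inert to LiAlH4 at this temperature.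

**Step 9**
Reactants: 13 diol
Product: 15 (1R,5S,8R)-8-(but-3-yn-1-yl)-1,5-dimethyl-6-oxabicyclo[3.2.1]octane, via primary triflate 14 (not isolated)
Conditions: Tf2O (1.05 equiv), 2,6-lutidine (2.5 equiv), CH2Cl2, −78 → 0 °C
Reagents that add atoms: none
Why: In this intramolecular Williamson-type etherification the primary hydroxyl is triflated selectively at low temperature and the 1,3-diaxial tertiary hydroxyl displaces the neopentyl triflate 5-exo-tet, so the C10–O bond and all three stereocentres stay untouched.

**Step 10**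
Reactants: 15 ether alkyne
Product: 17 (1R,5S,8R)-1,5-dimethyl-8-{(3Z)-3-[(trimethylsilyl)methyl]hexa-3,5-dien-1-yl}-6-oxabicyclo[3.2.1]octane, via alkenylcopper 16 (not isolated)
Conditions: Me3SiCH2MgCl, CuBr·SMe2, Et2O/Me2S, −40 °C; 15, −25 → −10 °C; then ZnBr2, Pd(PPh3)4 (5 mol %), vinyl bromide, THF, −10 °C → rt
Reagents that add atoms: (trimethylsilyl)methylmagnesium chloride, C[Si](C)(C)C[Mg]Cl; vinyl bromide, C=CBr
Why: Syn-carbocupration of the terminal alkyne puts Me3SiCH2 on C8 and copper on C9 on the same side, and Negishi-type alkenyl–alkenyl coupling after copper-to-zinc exchange proceeds with retention, so C11 ends cis to C17 and trans to C7 (Z).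

**Step 11**
Reactants: 17 silyl diene; 18 4-bromofuran-2(5H)-one
Product: 20 4-{(3Z)-6-[(1R,5S,8R)-1,5-dimethyl-6-oxabicyclo[3.2.1]octan-8-yl]-4-[(trimethylsilyl)methyl]hex-3-en-1-yl}furan-2(5H)-one, via B-alkyl-9-BBN borane 19 (not isolated)
Conditions: 9-BBN-H, THF, 0 °C → rt; then 18, PdCl2(dppf) (5 mol %), AsPh3, Cs2CO3, DMF/THF/H2O, rt
Reagents that add atoms: none
Why: 9-BBN hydroborates only the monosubstituted C11=C12 terminus, with boron on C12 and the hindered trisubstituted allylsilane left alone, and B-alkyl Suzuki–Miyaura coupling with the β-bromobutenolide forms C12–C13.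

**Step 12**
Reactants: 20 ether allylsilane butenolide
Product: 22 andrograpanin, ent-19-hydroxylabda-8(17),13-dien-16,15-olide (4R,5S,9R,10S), via silyl ether 21 (not isolated)
Conditions: TMSOTf (0.3 equiv), 2,6-di-tert-butyl-4-methylpyridine (0.5 equiv), CH2Cl2 (0.005 M), −78 → −30 °C; then citric acid, MeOH, 0 °C
Reagents that add atoms: none
Why: Proposed new method: TMSOTf silylates the bridging ether oxygen, the strained tertiary C10–O bond of the 6-oxabicyclo[3.2.1]octane ionises with O19 leaving as its silyl ether, the C8=C9 allylsilane attacks C10 through C9, and the β-silyl cation at C8 hands Me3Si+ back to triflate, which forms C8=C17 and regenerates TMSOTf, so the event is an aprotic, silyl-transfer-catalysed isomerisation of 20 to 21. The closest known reaction types are the allylsilane-terminated cation–olefin cyclisation (started from epoxides, acetals or allylic alcohols), the Lewis-acid SN1 allylation of tertiary alkyl halides and alcohols by allylsilanes, and the cleavage of tert-alkyl ethers by silyl triflates; the new element is a saturated tertiary dialkyl ether as initiator. Ring B closes 6-endo-trig at the C8=C9 bond through a chair-like transition state with the C5–C6 bond equatorial on ring A. C10 is set by attack of C9 on the face opposite the departing O19, which is also the face the equatorial C6–C7–C8 tether reaches in a chair, so C20 is pushed axial and cis to C19 and the decalin is trans; C9 is set by the Z geometry of the allylsilane, which holds C11 trans to C7 and therefore equatorial. The step needs ionisation to outrun protodesilylation and E1 loss from C10: the cycle forms no Brønsted acid, the hindered pyridine takes up adventitious acid, ring strain lowers the barrier to heterolysis, and return of O19 only regenerates 20. The electron-poor butenolide C13=C14 bond is not nucleophilic enough to compete and is at most reversibly silylated at its carbonyl oxygen.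

**Step 13**
Reactants: 22 andrograpanin
Product: 23 ent-19-acetoxylabda-8(17),13-dien-16,15-olide (4R,5S,9R,10S), the target
Conditions: Ac2O, pyridine, DMAP (cat.), CH2Cl2, rt
Reagents that add atoms: acetic anhydride, CC(=O)OC(C)=O
Why: DMAP-catalysed acetylation of the only hydroxyl group is mild enough for the exocyclic alkene and the butenolide and touches no stereocentre.

**Compound list**

1 | 2,3-dimethylbenzoyl chloride | Cc1cccc(C(=O)Cl)c1C | starting material
2 | (R)-2-(methoxymethyl)pyrrolidine | COC[C@H]1CCCN1 | starting material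
3 | (R)-(2,3-dimethylphenyl)[2-(methoxymethyl)pyrrolidin-1-yl]methanone | COC[C@H]1CCCN1C(=O)c1cccc(C)c1C | intermediate
4 | tert-butyl(2-iodoethoxy)dimethylsilane | CC(C)(C)[Si](C)(C)OCCI | starting material
5 | benzylic lithium species from 3 (Li on the 2-CH2) | [Li]Cc1c(C)cccc1C(=O)N1CCC[C@@H]1COC | intermediate
6 | (R)-{2-[3-(tert-butyldimethylsilyloxy)propyl]-3-methylphenyl}[2-(methoxymethyl)pyrrolidin-1-yl]methanone | COC[C@H]1CCCN1C(=O)c1cccc(C)c1CCCO[Si](C)(C)C(C)(C)C | intermediate
7 | potassium amide enolate of the 1,4-dihydrobenzamide | [K+].[O-]C(N1CCC[C@@H]1COC)=C1C=CCC(C)=C1CCCO[Si](C)(C)C(C)(C)C | intermediate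
8 | {(1R)-2-[3-(tert-butyldimethylsilyloxy)propyl]-1,3-dimethylcyclohexa-2,5-dien-1-yl}[(2R)-2-(methoxymethyl)pyrrolidin-1-yl]methanone | C[C@@]1(C(=O)N2CCC[C@@H]2COC)C=CCC(C)=C1CCCO[Si](C)(C)C(C)(C)C | intermediate
9 | {(1R)-2-[3-(tert-butyldimethylsilyloxy)propyl]-1,3-dimethylcyclohex-2-en-1-yl}[(2R)-2-(methoxymethyl)pyrrolidin-1-yl]methanone | C[C@@]1(C(=O)N2CCC[C@@H]2COC)CCCC(C)=C1CCCO[Si](C)(C)C(C)(C)C | intermediate
10 | (1R,5S,8R)-8-(3-hydroxypropyl)-1,5-dimethyl-6-oxabicyclo[3.2.1]octan-7-one | C[C@@]12CCC[C@@](C)(C(=O)O1)[C@H]2CCCO | intermediate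
11 | 3-[(1R,5S,8R)-1,5-dimethyl-7-oxo-6-oxabicyclo[3.2.1]octan-8-yl]propanal | C[C@@]12CCC[C@@](C)(C(=O)O1)[C@H]2CCC=O | intermediate
12 | (1R,5S,8R)-8-(but-3-yn-1-yl)-1,5-dimethyl-6-oxabicyclo[3.2.1]octan-7-one | C[C@@]12CCC[C@@](C)(C(=O)O1)[C@H]2CCC#C | intermediate
13 | (1S,2R,3R)-2-(but-3-yn-1-yl)-3-(hydroxymethyl)-1,3-dimethylcyclohexan-1-ol | C[C@]1(O)CCC[C@@](C)(CO)[C@H]1CCC#C | intermediate
14 | [(1R,2R,3S)-2-(but-3-yn-1-yl)-3-hydroxy-1,3-dimethylcyclohexyl]methyl trifluoromethanesulfonate | C[C@]1(O)CCC[C@@](C)(COS(=O)(=O)C(F)(F)F)[C@H]1CCC#C | intermediate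
15 | (1R,5S,8R)-8-(but-3-yn-1-yl)-1,5-dimethyl-6-oxabicyclo[3.2.1]octane | C[C@@]12CCC[C@@](C)(CO1)[C@H]2CCC#C | intermediate
16 | (Z)-alkenylcopper (Cu on C9, cis to CH2SiMe3 on C8) | C[C@@]12CCC[C@@](C)(CO1)[C@H]2CC/C(C[Si](C)(C)C)=C/[Cu] | intermediate
17 | (1R,5S,8R)-1,5-dimethyl-8-{(3Z)-3-[(trimethylsilyl)methyl]hexa-3,5-dien-1-yl}-6-oxabicyclo[3.2.1]octane | C[C@@]12CCC[C@@](C)(CO1)[C@H]2CC/C(C[Si](C)(C)C)=C/C=C | intermediate
18 | 4-bromofuran-2(5H)-one | O=C1C=C(Br)CO1 | starting material
19 | B-alkyl-9-BBN borane (boron on C12) | C[C@@]12CCC[C@@](C)(CO1)[C@H]2CC/C(C[Si](C)(C)C)=C/CCB1C2CCCC1CCC2 | intermediate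
20 | 4-{(3Z)-6-[(1R,5S,8R)-1,5-dimethyl-6-oxabicyclo[3.2.1]octan-8-yl]-4-[(trimethylsilyl)methyl]hex-3-en-1-yl}furan-2(5H)-one | C[C@@]12CCC[C@@](C)(CO1)[C@H]2CC/C(C[Si](C)(C)C)=C/CCC1=CC(=O)OC1 | intermediate
21 | 19-O-trimethylsilyl ether of andrograpanin | C=C1CC[C@@H]2[C@](C)(CO[Si](C)(C)C)CCC[C@@]2(C)[C@@H]1CCC1=CC(=O)OC1 | intermediate
22 | andrograpanin, ent-19-hydroxylabda-8(17),13-dien-16,15-olide | C=C1CC[C@@H]2[C@](C)(CO)CCC[C@@]2(C)[C@@H]1CCC1=CC(=O)OC1 | intermediate
23 | ent-19-acetoxylabda-8(17),13-dien-16,15-olide | C=C1CC[C@@H]2[C@](C)(COC(C)=O)CCC[C@@]2(C)[C@@H]1CCC1=CC(=O)OC1 | target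

Total step count: 13. Longest linear sequence: 13 steps, from 1 to 23.

**Steps most likely to fail**

**Step 12.**
- *What may go wrong:* silylation and heterolysis of the hindered ether may be slower than loss of the silyl group to adventitious acid. Proton loss from C10 may also drain the catalyst.
- *Fallback:* it sets out from diol 13 and comes back at target 23. It replaces the temporary ring by an ordinary tertiary leaving group that known chemistry can ionise.
  - Selective acetylation of the primary hydroxyl (Ac2O, pyridine, 0 °C) would give the hydroxy acetate F1.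
  - Silylation of the tertiary hydroxyl (TMSOTf, 2,6-lutidine) would give the silyl ether F2.
  - The chemistry of step 10 would lead through the alkenylcopper F3 to the silyl diene F4.
  - The chemistry of step 11 would lead through the borane F5 to the acetoxy silyloxy allylsilane F6.
  - Ring B would then be closed by the known InCl3/Me3SiBr-catalysed SN1 allylation of tertiary aliphatic alcohols and their silyl ethers by allylsilanes (CH2Cl2/hexane, rt). This would give 23 directly. C10 and C9 would then be controlled only by the equatorial C5 tether, the chair transition state and the Z-olefin.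

**Step 10.**
- *What may go wrong:* the poorly nucleophilic α-silyl copper reagent may add sluggishly to the alkyne. Olefin geometry may erode, or homocoupling may intervene, during the copper–zinc–palladium relay.
- *Fallback:* it sets out from alkyne 15 and comes back at 20. It takes the olefin geometry from a ring instead of from a carbometalation.
  - Lithiation (n-BuLi, THF/DMPU) and opening of ethylene oxide would give the homopropargylic alcohol F7.
  - 5-endo-dig cycloisomerisation with PdCl2(MeCN)2 would give the 5-alkyl-2,3-dihydrofuran F8.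
  - Nickel-catalysed Kumada-type coupling of its enol ether C–O bond with Me3SiCH2MgCl (NiCl2(PPh3)2, benzene/Et2O, reflux) proceeds with retention. It would give the Z-homoallylic alcohol F9, with CH2SiMe3 cis to C11.
  - Appel iodination (I2, PPh3, imidazole) would give the iodide F10.
  - Zinc insertion would give the alkylzinc iodide F11, and base-free Negishi coupling with 18 (PdCl2(dppf), THF/DMA) would give 20.

**Step 9.**
- *What may go wrong:* substitution at the neopentyl C19 may be slow. Sulfonylation and elimination of the tertiary alcohol, or a 1,2-shift from the triflate, could then compete.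
- *Fallback:* it sets out from lactone 12 and comes back at 15, bypassing 13 and 14. It never breaks a C–O bond at C19 by substitution.
  - DIBAL-H (toluene, −78 °C) would give the lactol F12.
  - Ionic reduction of its oxocarbenium ion (Et3SiH, BF3·OEt2, CH2Cl2, −78 °C) would give the ether 15.

**Further compounds**

F1 | step 12 | [(1R,2R,3S)-2-(but-3-yn-1-yl)-3-hydroxy-1,3-dimethylcyclohexyl]methyl acetate | C[C@]1(O)CCC[C@@](C)(COC(C)=O)[C@H]1CCC#C
F2 | step 12 | [(1R,2R,3S)-2-(but-3-yn-1-yl)-1,3-dimethyl-3-(trimethylsilyloxy)cyclohexyl]methyl acetate | C[C@]1(O[Si](C)(C)C)CCC[C@@](C)(COC(C)=O)[C@H]1CCC#C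
F3 | step 12 | (Z)-alkenylcopper derived from F2 | C[C@]1(O[Si](C)(C)C)CCC[C@@](C)(COC(C)=O)[C@H]1CC/C(C[Si](C)(C)C)=C/[Cu]
F4 | step 12 | (3Z)-3-[(trimethylsilyl)methyl]hexa-3,5-dienyl analogue of F2 | C[C@]1(O[Si](C)(C)C)CCC[C@@](C)(COC(C)=O)[C@H]1CC/C(C[Si](C)(C)C)=C/C=C
F5 | step 12 | B-alkyl-9-BBN borane derived from F4 | C[C@]1(O[Si](C)(C)C)CCC[C@@](C)(COC(C)=O)[C@H]1CC/C(C[Si](C)(C)C)=C/CCB1C2CCCC1CCC2
F6 | step 12 | monocyclic 19-acetoxy-10-trimethylsilyloxy Z-allylsilane butenolide | C[C@]1(O[Si](C)(C)C)CCC[C@@](C)(COC(C)=O)[C@H]1CC/C(C[Si](C)(C)C)=C/CCC1=CC(=O)OC1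
F7 | step 10 | 6-[(1R,5S,8R)-1,5-dimethyl-6-oxabicyclo[3.2.1]octan-8-yl]hex-3-yn-1-ol | C[C@@]12CCC[C@@](C)(CO1)[C@H]2CCC#CCCO
F8 | step 10 | (1R,5S,8R)-8-[2-(4,5-dihydrofuran-2-yl)ethyl]-1,5-dimethyl-6-oxabicyclo[3.2.1]octane | C[C@@]12CCC[C@@](C)(CO1)[C@H]2CCC1=CCCO1
F9 | step 10 | (3Z)-6-[(1R,5S,8R)-1,5-dimethyl-6-oxabicyclo[3.2.1]octan-8-yl]-4-[(trimethylsilyl)methyl]hex-3-en-1-ol | C[C@@]12CCC[C@@](C)(CO1)[C@H]2CC/C(C[Si](C)(C)C)=C/CCO
F10 | step 10 | primary iodide derived from F9 | C[C@@]12CCC[C@@](C)(CO1)[C@H]2CC/C(C[Si](C)(C)C)=C/CCI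
F11 | step 10 | alkylzinc iodide derived from F10 | C[C@@]12CCC[C@@](C)(CO1)[C@H]2CC/C(C[Si](C)(C)C)=C/CC[Zn]I
F12 | step 9 | (1R,5S,8R)-8-(but-3-yn-1-yl)-1,5-dimethyl-6-oxabicyclo[3.2.1]octan-7-ol (lactol, both C7 epimers) | C[C@@]12CCC[C@@](C)(C(O)O1)[C@H]2CCC#C
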